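**Retrosynthetic overview**
1. GA65 ⇐ ester cleavage, C15 ketone reduction and C16 methylenation of a 17-nor-15-ketone diester.
2. Ring D is closed last (C13–C16 bond) by cyclisation of a methyl-ketone enol silane onto an allyl cation in the tricycle of rings A B C.
3. Rings B and C are formed together by an intramolecular Diels–Alder reaction (C8–C9 and C13–C14): an α-methylene ketone on the C5 arm adds to a 1-acetoxydiene on quaternary C10.
4. Ring A is bought as a cyclohexenone: C4 by copper-catalysed asymmetric conjugate methylation, C5 by enolate alkylation, C10 by aldehyde α-allylation.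
5. Ring order: A (starting material) → B + C (one operation) → D.

Assumption: locants C1–C20 are gibberellane numbers; α/β mean below/above the plane of the usual gibberellin drawing (C19, C20 α; H-5, H-9, C7, C15 β); skeleton compounds 6–18 are C6 epimer mixtures (7 also at C10) and carry no stereo mark there.

**Step 1**
Reactants: 1 methyl 3-oxocyclohex-1-ene-1-carboxylate; 2 methyl 2-iodoacetate
Product: 3 methyl (1R,2R)-2-(2-methoxy-2-oxoethyl)-1-methyl-3-oxocyclohexane-1-carboxylate
Conditions: Me2Zn, Cu(OTf)2 (5 mol %), chiral sulfonate-bearing imidazolinium salt (carbene ligand precursor, 5 mol %, enantiomer giving 1R), Et2O, −30 °C; then DMPU, 2, −30 → 0 °C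
Reagents that add atoms: dimethylzinc, C[Zn]C
Why: Copper-catalysed asymmetric conjugate addition of Me2Zn to the β-ester enone sets the C4 quaternary centre under catalyst control, and the regiodefined zinc enolate is C-alkylated at C5 anti to the larger C4 methyl group, so the arm ends equatorial and cis to the C4 ester (the C5 epimer, α to the ketone, equilibrates toward the same isomer).

**Step 2**
Reactants: 3 methyl (1R,2R)-2-(2-methoxy-2-oxoethyl)-1-methyl-3-oxocyclohexane-1-carboxylate
Product: 4 methyl 2-(2-methoxy-2-oxoethyl)-3-(methoxymethylidene)-1-methylcyclohexane-1-carboxylate (C4 and C5 as in 3; E/Z mixture)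
Conditions: Ph3P(CH2OMe)Cl, KOt-Bu, THF, 0 → 25 °C
Reagents that add atoms: (methoxymethyl)triphenylphosphonium chloride, COC[P+](c1ccccc1)(c1ccccc1)c1ccccc1.[Cl-]
Why: Wittig olefination of the ketone with the methoxymethylene ylide (esters do not react) adds C20 as an enol ether; no stereocentre is created and the E/Z ratio is irrelevant.

**Step 3**
Reactants: 4 methyl 2-(2-methoxy-2-oxoethyl)-3-(methoxymethylidene)-1-methylcyclohexane-1-carboxylate; 5 3-bromoprop-1-yne
Product: 6 methyl 2-(1-methoxy-1-oxopent-4-yn-2-yl)-3-(methoxymethylidene)-1-methylcyclohexane-1-carboxylate (C6 epimers)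
Conditions: LDA, THF, −78 °C; 5, −78 → −20 °C
Reagents that add atoms: none
Why: Ester enolate alkylation: LDA removes a proton from the only enolisable position (C6) and SN2 reaction with propargyl bromide installs C8, C15 and C16 as a masked acetonyl group; C6 forms as a mixture that is corrected in step 11.

**Step 4**
Reactants: 6 methyl 2-(1-methoxy-1-oxopent-4-yn-2-yl)-3-(methoxymethylidene)-1-methylcyclohexane-1-carboxylate
Product: 7 methyl 3-formyl-2-(1-methoxy-1-oxopent-4-yn-2-yl)-1-methylcyclohexane-1-carboxylate (C6 and C10 epimers)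
Conditions: 2 M aq HCl, THF, 25 °C
Reagents that add atoms: water, O
Why: Acid hydrolysis of the enol ether (oxocarbenium ion, then hemiacetal) unveils the C20 aldehyde; the new C10 centre is a mixture that is erased in step 5.

**Step 5**
Reactants: 7 methyl 3-formyl-2-(1-methoxy-1-oxopent-4-yn-2-yl)-1-methylcyclohexane-1-carboxylate; 8 3-bromoprop-1-ene
Product: 9 methyl 3-formyl-2-(1-methoxy-1-oxopent-4-yn-2-yl)-1-methyl-3-(prop-2-enyl)cyclohexane-1-carboxylate (4α-CO2Me; 5β-H; 10α-CHO; 10β-allyl; C6 epimers)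
Conditions: KOt-Bu, THF, 0 °C; 8; then PhMe, 120 °C
Reagents that add atoms: none
Why: α-Alkylation of the α-branched aldehyde enolate (any O-allyl enol ether converges by Claisen rearrangement on heating): allyl enters C10 equatorially on the β face, anti to the C5 arm and away from the axial C4 ester, so the formyl group ends axial (α) and C9 is trans to C6.

**Step 6**
Reactants: 9 methyl 3-formyl-2-(1-methoxy-1-oxopent-4-yn-2-yl)-1-methyl-3-(prop-2-enyl)cyclohexane-1-carboxylate
Product: 10 methyl 3-formyl-2-(1-methoxy-1,4-dioxopentan-2-yl)-1-methyl-3-(prop-2-enyl)cyclohexane-1-carboxylate (ring centres as in 9)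
Conditions: (Ph3P)AuNTf2 (2 mol %), 1,4-dioxane/H2O, 60 °C
Reagents that add atoms: water, O
Why: Gold-catalysed Markovnikov hydration of the terminal alkyne (assisted by the neighbouring ester carbonyl) gives the methyl ketone without touching the alkene, aldehyde or esters; no stereocentre is affected.

**Step 7**
Reactants: 10 methyl 3-formyl-2-(1-methoxy-1,4-dioxopentan-2-yl)-1-methyl-3-(prop-2-enyl)cyclohexane-1-carboxylate; 11 prop-2-enal
Product: 12 methyl 3-formyl-2-(1-methoxy-1,4-dioxopentan-2-yl)-1-methyl-3-[(E)-4-oxobut-2-enyl]cyclohexane-1-carboxylate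
Conditions: 11 (5 equiv), second-generation Hoveyda–Grubbs catalyst (5 mol %), CH2Cl2, 40 °C
Reagents that add atoms: none
Why: Olefin cross-metathesis of the unhindered terminal alkene with acrolein gives the (E)-enal under thermodynamic control; the other carbonyl groups are spectators.

**Step 8**
Reactants: 12 methyl 3-formyl-2-(1-methoxy-1,4-dioxopentan-2-yl)-1-methyl-3-[(E)-4-oxobut-2-enyl]cyclohexane-1-carboxylate
Product: 13 methyl 3-[(1E,3E)-4-acetoxybuta-1,3-dienyl]-3-formyl-2-(1-methoxy-1,4-dioxopentan-2-yl)-1-methylcyclohexane-1-carboxylate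
Conditions: Ac2O, Et3N, DMAP (cat.), PhMe, 60 °C
Reagents that add atoms: acetic anhydride, CC(=O)OC(C)=O
Why: Dienol acetate formation: γ-deprotonation of the enal and O-acetylation give the conjugated (1E,3E)-1-acetoxydiene; the non-enolisable C20 aldehyde and the less acidic methyl ketone do not react.

**Step 9**
Reactants: 13 methyl 3-[(1E,3E)-4-acetoxybuta-1,3-dienyl]-3-formyl-2-(1-methoxy-1,4-dioxopentan-2-yl)-1-methylcyclohexane-1-carboxylate
Product: 15 tricyclic cycloadduct of rings A B C (4α-CO2Me; 4β-Me; 5β-H; 6-CO2Me; 8β-acetyl; 9β-H; 10α-CHO; 13α-OAc; 11-ene; C6 epimers), via α-methylene ketone 14 (not isolated)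
Conditions: (CH2O)n, PhNHMe·CF3CO2H, THF, 65 °C; then PhMe, BHT, 110 °C
Reagents that add atoms: formaldehyde (as paraformaldehyde), C=O
Why: Key step: Mannich-type α-methylenation at the more substituted ketone α-carbon (C8) generates the enone, which undergoes an intramolecular Diels–Alder reaction with the acetoxydiene to form C8–C9 and C13–C14 (rings B and C at once); the trans A/B relationship is already fixed by C5 and C10, the tether-endo/acetyl-exo transition state preferred by α-substituted enones gives the cis B/C fusion and puts the (E)-acetoxy group cis to C6 and C10 (α, trans to the acetyl group), and the diene reacts on the face where it eclipses the small planar formyl group instead of the ring A methylene (allylic strain), which sets C8 and C9 as in the target.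

**Step 10**
Reactants: 15 tricyclic cycloadduct of rings A B C (4α-CO2Me; 4β-Me; 5β-H; 6-CO2Me; 8β-acetyl; 9β-H; 10α-CHO; 13α-OAc; 11-ene; C6 epimers)
Product: 17 dimethyl 15,20-dioxo-17-norgibberell-11-ene-7,19-dioate (C6 epimers), via trimethylsilyl enol ether 16 (not isolated)
Conditions: Et3N (1.1 equiv), TMSOTf (1.4 equiv), CH2Cl2 (0.01 M), −78 °C; then −78 → −20 °C; aq NaHCO3
Reagents that add atoms: trimethylsilyl trifluoromethanesulfonate, C[Si](C)(C)OS(=O)(=O)C(F)(F)F (its silyl group is carried only by 16)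
Why: Lewis-acid SN1 allylic alkylation of an enol silane (Mukaiyama type): the methyl ketone becomes its silyl enol ether, the excess TMSOTf ionises the allylic acetate, and C16 attacks the allyl cation at its less hindered terminus C13 from the only face it can reach (β, anti to the departing acetate), closing ring D.

**Step 11**
Reactants: 17 dimethyl 15,20-dioxo-17-norgibberell-11-ene-7,19-dioate (C6 epimers)
Product: 19 dimethyl 15,20-dioxo-17-norgibberellane-7,19-dioate (6β-ester), via C6-epimeric saturated ketone 18 (not isolated)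
Conditions: H2 (1 atm), 10 % Pd/C, MeOH, 25 °C; filter; NaOMe (2 equiv), MeOH, 60 °C
Reagents that add atoms: none
Why: Heterogeneous hydrogenation saturates the only C=C bond and methoxide then epimerises the ester α-centre C6 to the thermodynamically preferred 6β-ester (trans to the C4–C5 bond); the aldehyde and the bridgehead centres cannot epimerise.

**Step 12**
Reactants: 19 dimethyl 15,20-dioxo-17-norgibberellane-7,19-dioate (6β-ester)
Product: 20 dimethyl 15,20-dioxogibberell-16-ene-7,19-dioate (15-oxo-GA24 dimethyl ester)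
Conditions: (CH2O)n, PhNHMe·CF3CO2H, THF, 65 °C
Reagents that add atoms: formaldehyde (as paraformaldehyde), C=O
Why: Mannich-type α-methylenation at C16, the only enolisable α-position of the bridged ketone (C8 is quaternary), gives the exocyclic enone; the non-enolisable aldehyde is unaffected.

**Step 13**
Reactants: 20 dimethyl 15,20-dioxogibberell-16-ene-7,19-dioate (15-oxo-GA24 dimethyl ester)
Product: 21 GA65 dimethyl ester (dimethyl 15β-hydroxy-20-oxogibberell-16-ene-7,19-dioate)
Conditions: NaBH4, CeCl3·7H2O, MeOH, −78 → −40 °C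
Reagents that add atoms: none
Why: Luche 1,2-reduction: hydride attacks the C15 ketone from the exo face of the bicyclo[3.2.1]octane (away from the three-carbon bridge) to give the endo 15β-alcohol, while the hindered neopentyl aldehyde is masked as its hemiacetal under the CeCl3/MeOH conditions.

**Step 14**
Reactants: 21 GA65 dimethyl ester (dimethyl 15β-hydroxy-20-oxogibberell-16-ene-7,19-dioate)
Product: 22 GA65 (15β-hydroxy-20-oxogibberell-16-ene-7,19-dioic acid)
Conditions: NaSEt (10 equiv), HMPA, 25 → 50 °C; then 1 M HCl, 0 °C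
Reagents that add atoms: none
Why: SN2 demethylation of both methyl esters by thiolate (attack at the unhindered O-methyl carbon, so the hindered C19 ester also cleaves) leaves the aldehyde, the allylic alcohol and all stereocentres untouched and gives the diacid on acidification.

**Compound list**
1 | methyl 3-oxocyclohex-1-ene-1-carboxylate | COC(=O)C1=CC(=O)CCC1 | starting material
2 | methyl 2-iodoacetate | COC(=O)CI | starting material
3 | methyl (1R,2R)-2-(2-methoxy-2-oxoethyl)-1-methyl-3-oxocyclohexane-1-carboxylate | O=C1CCC[C@@](C)(C(=O)OC)[C@H]1CC(=O)OC | intermediate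
4 | methyl 2-(2-methoxy-2-oxoethyl)-3-(methoxymethylidene)-1-methylcyclohexane-1-carboxylate (C4 and C5 as in 3; E/Z mixture) | COC=C1CCC[C@@](C)(C(=O)OC)[C@H]1CC(=O)OC | intermediate
5 | 3-bromoprop-1-yne (propargyl bromide) | C#CCBr | starting material
6 | methyl 2-(1-methoxy-1-oxopent-4-yn-2-yl)-3-(methoxymethylidene)-1-methylcyclohexane-1-carboxylate (C6 epimers) | COC=C1CCC[C@@](C)(C(=O)OC)[C@H]1C(CC#C)C(=O)OC | intermediate
7 | methyl 3-formyl-2-(1-methoxy-1-oxopent-4-yn-2-yl)-1-methylcyclohexane-1-carboxylate (C6 and C10 epimers) | O=CC1CCC[C@@](C)(C(=O)OC)[C@H]1C(CC#C)C(=O)OC | intermediate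
8 | 3-bromoprop-1-ene (allyl bromide) | C=CCBr | starting material
9 | methyl 3-formyl-2-(1-methoxy-1-oxopent-4-yn-2-yl)-1-methyl-3-(prop-2-enyl)cyclohexane-1-carboxylate (4α-CO2Me; 5β-H; 10α-CHO; 10β-allyl; C6 epimers) | C=CC[C@]1(C=O)CCC[C@@](C)(C(=O)OC)[C@H]1C(CC#C)C(=O)OC | intermediate
10 | methyl 3-formyl-2-(1-methoxy-1,4-dioxopentan-2-yl)-1-methyl-3-(prop-2-enyl)cyclohexane-1-carboxylate (ring centres as in 9) | C=CC[C@]1(C=O)CCC[C@@](C)(C(=O)OC)[C@H]1C(CC(C)=O)C(=O)OC | intermediate
11 | prop-2-enal (acrolein) | C=CC=O | starting material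
12 | methyl 3-formyl-2-(1-methoxy-1,4-dioxopentan-2-yl)-1-methyl-3-[(E)-4-oxobut-2-enyl]cyclohexane-1-carboxylate | O=C/C=C/C[C@]1(C=O)CCC[C@@](C)(C(=O)OC)[C@H]1C(CC(C)=O)C(=O)OC | intermediate
13 | methyl 3-[(1E,3E)-4-acetoxybuta-1,3-dienyl]-3-formyl-2-(1-methoxy-1,4-dioxopentan-2-yl)-1-methylcyclohexane-1-carboxylate | CC(=O)O/C=C/C=C/[C@]1(C=O)CCC[C@@](C)(C(=O)OC)[C@H]1C(CC(C)=O)C(=O)OC | intermediate
14 | methyl 3-[(1E,3E)-4-acetoxybuta-1,3-dienyl]-3-formyl-2-(1-methoxy-3-methylidene-1,4-dioxopentan-2-yl)-1-methylcyclohexane-1-carboxylate (α-methylene ketone) | CC(=O)O/C=C/C=C/[C@]1(C=O)CCC[C@@](C)(C(=O)OC)[C@H]1C(C(=C)C(C)=O)C(=O)OC | intermediate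
15 | tricyclic cycloadduct of rings A B C (4α-CO2Me; 4β-Me; 5β-H; 6-CO2Me; 8β-acetyl; 9β-H; 10α-CHO; 13α-OAc; 11-ene; C6 epimers), that is dimethyl 13α-acetoxy-15,20-dioxo-13,16-seco-17-norgibberell-11-ene-7,19-dioate | CC(=O)O[C@H]1C=C[C@H]2[C@]3(C=O)CCC[C@@](C)(C(=O)OC)[C@H]3C(C(=O)OC)[C@]2(C1)C(C)=O | intermediate
16 | trimethylsilyl enol ether of the 8β-acetyl group of 15 | CC(=O)O[C@H]1C=C[C@H]2[C@]3(C=O)CCC[C@@](C)(C(=O)OC)[C@H]3C(C(=O)OC)[C@]2(C1)C(=C)O[Si](C)(C)C | intermediate
17 | dimethyl 15,20-dioxo-17-norgibberell-11-ene-7,19-dioate (C6 epimers) | C1[C@@H]2C=C[C@H]3[C@]4(C=O)CCC[C@@](C)(C(=O)OC)[C@H]4C(C(=O)OC)[C@]3(C2)C1=O | intermediate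
18 | dimethyl 15,20-dioxo-17-norgibberellane-7,19-dioate (C6 epimers) | C1[C@@H]2CC[C@H]3[C@]4(C=O)CCC[C@@](C)(C(=O)OC)[C@H]4C(C(=O)OC)[C@]3(C2)C1=O | intermediate
19 | dimethyl 15,20-dioxo-17-norgibberellane-7,19-dioate (6β-ester) | C1[C@@H]2CC[C@H]3[C@]4(C=O)CCC[C@@](C)(C(=O)OC)[C@H]4[C@H](C(=O)OC)[C@]3(C2)C1=O | intermediate
20 | dimethyl 15,20-dioxogibberell-16-ene-7,19-dioate (15-oxo-GA24 dimethyl ester) | C=C1[C@@H]2CC[C@H]3[C@]4(C=O)CCC[C@@](C)(C(=O)OC)[C@H]4[C@H](C(=O)OC)[C@]3(C2)C1=O | intermediate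
21 | GA65 dimethyl ester (dimethyl 15β-hydroxy-20-oxogibberell-16-ene-7,19-dioate) | C=C1[C@@H]2CC[C@H]3[C@]4(C=O)CCC[C@@](C)(C(=O)OC)[C@H]4[C@H](C(=O)OC)[C@]3(C2)[C@@H]1O | intermediate
22 | GA65 (15β-hydroxy-20-oxogibberell-16-ene-7,19-dioic acid) | C=C1[C@@H]2CC[C@H]3[C@]4(C=O)CCC[C@@](C)(C(=O)O)[C@H]4[C@H](C(=O)O)[C@]3(C2)[C@@H]1O | target

**Totals and risks**
Total step count: 14. Longest linear sequence: 14 steps (from 1).

Most likely to fail: step 9, step 10 and step 1.

Step 9 (methylenation and Diels–Alder; forced "meta" polarity, and facial and fusion selectivity that rest on conformational arguments). The fallback sets out from 10 and comes back at 15; it moves the C13 oxygen to after the cycloaddition. Cross-metathesis of 10 with (Z)-but-2-ene-1,4-diyl diacetate gives the allylic acetate F3. Palladium-catalysed 1,4-elimination (Pd(PPh3)4, Et3N, dioxane, 100 °C) gives the electronically neutral (E)-buta-1,3-dienyl compound F4. The same one-pot methylenation (through the α-methylene ketone F5, not isolated) and intramolecular Diels–Alder reaction give the C13-unsubstituted cycloadduct F6. Allylic C–H acetoxylation (Pd(OAc)2, 1,4-benzoquinone, AcOH) at the unhindered allylic methylene C13 then gives 15 or its C13 epimer F7; both ionise to the same cation in step 10.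

Step 10 (cationic ring D closure; possible elimination or attack at C11). The fallback sets out from 15 and comes back at 17; it makes the bond through a π-allylpalladium complex. Methanolysis (K2CO3, MeOH) gives the 13α-allylic alcohol F8. Mitsunobu inversion (4-nitrobenzoic acid, PPh3, DIAD) gives the 13β-(4-nitrobenzoate) F9, whose leaving group is cis to the acetyl group. Pd(PPh3)4 with KHMDS ionises it with inversion and the ketone enolate attacks C13 anti to palladium (Tsuji–Trost alkylation, net retention) to give 17.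

Step 1 (alkylation of a hindered zinc enolate; C5 selectivity). The fallback sets out from 1 and comes back at 3. After the same conjugate addition the enolate is trapped by palladium-catalysed allylation (allyl acetate, Pd(PPh3)4) to give methyl (1R,2R)-1-methyl-3-oxo-2-(prop-2-enyl)cyclohexane-1-carboxylate F1. Oxidative cleavage (RuCl3, NaIO4) gives 2-[(1R,2R)-2-(methoxycarbonyl)-2-methyl-6-oxocyclohexyl]acetic acid F2. Esterification (TMSCHN2, MeOH) gives 3.

**Further compounds**
F1 | step 1 | methyl (1R,2R)-1-methyl-3-oxo-2-(prop-2-enyl)cyclohexane-1-carboxylate | O=C1CCC[C@@](C)(C(=O)OC)[C@H]1CC=C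
F2 | step 1 | 2-[(1R,2R)-2-(methoxycarbonyl)-2-methyl-6-oxocyclohexyl]acetic acid | O=C1CCC[C@@](C)(C(=O)OC)[C@H]1CC(=O)O
F3 | step 9 | methyl 3-[(E)-4-acetoxybut-2-enyl]-3-formyl-2-(1-methoxy-1,4-dioxopentan-2-yl)-1-methylcyclohexane-1-carboxylate | CC(=O)OC/C=C/C[C@]1(C=O)CCC[C@@](C)(C(=O)OC)[C@H]1C(CC(C)=O)C(=O)OC
F4 | step 9 | methyl 3-[(E)-buta-1,3-dienyl]-3-formyl-2-(1-methoxy-1,4-dioxopentan-2-yl)-1-methylcyclohexane-1-carboxylate | C=C/C=C/[C@]1(C=O)CCC[C@@](C)(C(=O)OC)[C@H]1C(CC(C)=O)C(=O)OC
F5 | step 9 | methyl 3-[(E)-buta-1,3-dienyl]-3-formyl-2-(1-methoxy-3-methylidene-1,4-dioxopentan-2-yl)-1-methylcyclohexane-1-carboxylate | C=C/C=C/[C@]1(C=O)CCC[C@@](C)(C(=O)OC)[C@H]1C(C(=C)C(C)=O)C(=O)OC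
F6 | step 9 | tricyclic cycloadduct of rings A B C without the 13-acetoxy group (otherwise as 15) | C1C=C[C@H]2[C@]3(C=O)CCC[C@@](C)(C(=O)OC)[C@H]3C(C(=O)OC)[C@]2(C1)C(C)=O
F7 | step 9 | 13β-acetoxy epimer of 15 | CC(=O)O[C@@H]1C=C[C@H]2[C@]3(C=O)CCC[C@@](C)(C(=O)OC)[C@H]3C(C(=O)OC)[C@]2(C1)C(C)=O
F8 | step 10 | 13α-hydroxy analogue of 15 (allylic alcohol) | O[C@H]1C=C[C@H]2[C@]3(C=O)CCC[C@@](C)(C(=O)OC)[C@H]3C(C(=O)OC)[C@]2(C1)C(C)=O
F9 | step 10 | 13β-(4-nitrobenzoyloxy) analogue of 15 | O=C(O[C@@H]1C=C[C@H]2[C@]3(C=O)CCC[C@@](C)(C(=O)OC)[C@H]3C(C(=O)OC)[C@]2(C1)C(C)=O)c1ccc(cc1)[N+](=O)[O-]
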